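- Free catalyst is single-handed, so follow a molecule of each hand through the same forks: binding to the catalyst, then capture by reagent. Take as a working rule that the two hands pass at a steady ratio of chances.

- Sunday's: left-handed substrate 1 M; right-handed substrate 1 M; reagent 1.5 equiv; free catalyst 0.2 mol%; added ligand 3.1 mM; run made earlier
- flask: left-handed substrate 1.0 M; reagent 1.00 equiv; free catalyst 0.2 mol%; added ligand 3.1 mM; right-handed substrate 1.0 M; time 10 d

- Sunday's (time / h: right-handed substrate / %, left-handed substrate / %, left-handed product / %): 12.0: 49.4, 27.8, 20.1; 25.0: 48.8, 14.7, 28.5; 40.0: 47.5, 6.5, 31.7; 50.0: 46.6, 4.4, 31.9

(scatter of a reading: 0.3 percentage points)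

1. whether the excess of right-handed substrate over left-handed substrate among what is left of the two reaches 80% by 10 d (yes / no)
2. the highest excess of right-handed substrate over left-handed substrate among what is left of the two up to 10 d

- free catalyst is single-handed; left-handed substrate and right-handed substrate are mirror images of each other, charged as a racemate, each of them at the stated concentration
- the earlier runs were read with a standard deviation of 0.3 percentage points
- steps thought possible: free catalyst + left-handed substrate <-> catalyst intermediate A; free catalyst + right-handed substrate <-> catalyst intermediate B; reagent + catalyst intermediate A -> free catalyst + left-handed product; reagent + catalyst intermediate B -> free catalyst + right-handed product; left-handed product <-> right-handed product; free catalyst + added ligand <-> idle complex; free catalyst <-> dormant form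

- Sunday's last reading gives a ratio of 34.5. This is the selectivity factor, the logarithm of the part left of left-handed substrate over the logarithm of the part left of right-handed substrate. It is a ratio reckoned from two readings, each read with a standard deviation of 0.3 percentage points, so treat it as rough.
- Turn the reagent first. The flask charges 1.00 equiv on the left-handed substrate, which makes reagent the limiting reagent: it can carry off half of the two substrates together. At that stop, the left-handed part left equals the right-handed part lost.
- Reckon that stop by hand. Sunday's right-handed substrate had lost 6.80% of its charge; take this as a first guess. The selectivity factor then puts the left-handed part left at 7.49%, so my excess at the stop is 85.0%.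
- Turn the time next. Sunday's left-handed substrate halved every 14.4 h late in the run, with 1.5 equiv of reagent, and the flask allows 10 d. Expect the flask to slow as its reagent thins, yet still to pass 80%.
- Set beside this the forecast: yes, with a top of 86%, which stands above my figure. Its ground: “Reagent then stops the reaction at 50% conversion”.
- The flask gives yes, with a top of 83.4%.

    free catalyst + left-handed substrate ⇌ catalyst intermediate A (K = 6.05 M⁻¹, k = 16.8 M⁻¹ min⁻¹)
    free catalyst + right-handed substrate ⇌ catalyst intermediate B (K = 0.580 M⁻¹, k = 5.36 M⁻¹ min⁻¹)
    reagent + catalyst intermediate A → free catalyst + left-handed product (k = 0.354 M⁻¹ min⁻¹)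
    reagent + catalyst intermediate B → free catalyst + right-handed product (k = 0.0858 M⁻¹ min⁻¹)
    left-handed product ⇌ right-handed product (k = 2.80 × 10⁻⁴ min⁻¹)
    free catalyst + added ligand ⇌ idle complex (K = 110 M⁻¹, k = 0.255 M⁻¹ min⁻¹)
    free catalyst ⇌ dormant form (K = 14.4, k = 9.24 × 10⁻⁵ min⁻¹)

- Enter the 8.6% of left-handed substrate left in the flask at 10.0 d into the selectivity factor: it returns 93.1% of the right-handed substrate and an excess of 83.1%, beside the flask's top of 83.4%. Compare the times: the flask crosses 80% at 6.94 d, earlier than the 10 d allowed, and at that limit reagent still stands at 2.8% of its charge.

The numbers in the tables stem from a simulated flask on assumed constants; the scatter is artificial.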